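**Plan**

- Retrosynthesis: ring C is opened by cutting O1–C8a and C2–C3 together. This gives aldehyde 18 (ring B, C2 and O1) and the 2-fluoroaryl methyl ketone 14, used as its enol silane 16. Ketone 14 is then cut at C4–C4a (acylation of an aryllithium) and at C6–C1'' (aryl–allyl coupling); the side chain comes from geranyl acetate.
- Forward: side chain (steps 1–3); ring A, bought as 5-fluororesorcinol, is substituted by two successive directed metalations (steps 4–6); enol silane (step 7); aldehyde (step 8); ring C is closed last (step 9); global deprotection (step 10).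
- Enabling feature: in ring C the C2–O1 unit is an aldehyde C=O lying between C3 (α to the C4 ketone, nucleophilic as the enol silane) and C8a (ortho to that ketone on ring A, meta to O5 and O7). A fluoride at C8a is therefore displaceable by SNAr, and the one C4 carbonyl activates both new bonds.
- Stereochemistry: C2 (S) is set by the catalyst in the aldol stage and kept with retention, since C2–O1 is never broken. 2''E comes from geranyl acetate; 5''E from a selenoxide syn-elimination.
- Regiochemistry (6- versus 8-substituent) is fixed because only the fluorine-bearing carbon can receive O1.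

Key step: step 9

Assumption: the (S,S) antipode of the bisphosphoramide catalyst is taken to expose the Si face of aldehyde 18, the sense needed for 2S; if a test aldol shows the opposite sense, the (R,R) antipode is used with no other change.

Abbreviations in names: MOM = methoxymethyl; TES = triethylsilyl.

**Route**

Step 1
Reactants: 1 geranyl acetate
Product: 2 6,7-epoxygeranyl acetate (racemic)
Conditions: mCPBA (1.0 equiv), NaHCO3, CH2Cl2, −20 → 0 °C
Reagents that add atoms: 3-chloroperoxybenzoic acid (mCPBA), OOC(=O)c1cccc(Cl)c1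
Why: Prilezhaev epoxidation should take the electron-rich 6,7-alkene because the 2,3-alkene is deactivated by the allylic acetate; the racemic epoxide stereocentre is destroyed in step 2.

Step 2
Reactants: 2 6,7-epoxygeranyl acetate
Product: 5 (2E,5E)-7-hydroxy-3,7-dimethylocta-2,5-dien-1-yl acetate, via hydroxy selenide 3 (not isolated), via selenoxide 4 (not isolated)
Conditions: PhSeSePh, NaBH4, EtOH, 0 °C → rt; then 30% H2O2, pyridine, THF, 0 °C → rt
Reagents that add atoms: none
Why: Epoxide-to-allylic-alcohol transposition by selenolate opening at the less hindered secondary carbon and selenoxide syn-elimination, which can only run toward C5 because C7 bears no hydrogen and should give the E-disubstituted alkene next to the tertiary alcohol.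

Step 3
Reactants: 5 (2E,5E)-7-hydroxy-3,7-dimethylocta-2,5-dien-1-yl acetate
Product: 6 TES-protected side-chain acetate
Conditions: Et3SiOTf, 2,6-lutidine, CH2Cl2, −78 → 0 °C
Reagents that add atoms: triethylsilyl trifluoromethanesulfonate, CC[Si](CC)(CC)OS(=O)(=O)C(F)(F)F
Why: Silyl triflate silylation of a hindered tertiary alcohol with a non-nucleophilic base; the allylic acetate is inert.

Step 4
Reactants: 7 5-fluorobenzene-1,3-diol
Product: 8 1-fluoro-3,5-bis(methoxymethoxy)benzene
Conditions: MOMCl, i-Pr2NEt, CH2Cl2, 0 °C → rt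
Reagents that add atoms: chloromethyl methyl ether, COCCl
Why: Double phenol O-alkylation (Williamson type) gives the bis-acetal, which is base-stable and later serves as directing group.

Step 5
Reactants: 8 1-fluoro-3,5-bis(methoxymethoxy)benzene; 6 TES-protected side-chain acetate
Product: 11 2-allylated 5-fluoro-1,3-bis(MOM-oxy)benzene carrying the full TES-protected side chain, via aryllithium 9 (not isolated), via arylzinc chloride 10 (not isolated)
Conditions: n-BuLi, THF, −40 °C; ZnCl2, −40 → 0 °C; then 6, Pd(PPh3)4 (5 mol%, zerovalent palladium), THF, rt → 45 °C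
Reagents that add atoms: none
Why: Directed ortho-metalation at the CH flanked by both acetal oxygens (para to fluorine, so no aryne can form), transmetalation to zinc and Negishi-type allyl–aryl coupling through a π-allylpalladium intermediate, which should deliver the aryl group to the unhindered CH2 terminus with retention of the 2E geometry.

Step 6
Reactants: 11 2-allylated 5-fluoro-1,3-bis(MOM-oxy)benzene
Product: 14 2-fluoroaryl methyl ketone, via ortho-fluoro aryllithium 12 (not isolated), via lithium hemiaminal 13 (not isolated)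
Conditions: n-BuLi, THF, −78 °C; N-methoxy-N-methylacetamide, −78 °C; then AcOH, −78 °C
Reagents that add atoms: N-methoxy-N-methylacetamide, CC(=O)N(C)OC
Why: Second directed ortho-metalation at the only ring CH (acidified by the adjacent fluorine, chelated by the adjacent acetal oxygen) followed by Weinreb acylation at −78 °C, where the ortho-fluoroaryllithium should not lose LiF and the chelated tetrahedral adduct prevents over-addition.

Step 7
Reactants: 14 2-fluoroaryl methyl ketone
Product: 16 trimethylsilyl enol ether of 14, via lithium enolate 15 (not isolated)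
Conditions: LiN(SiMe3)2, THF, −78 °C; Me3SiCl, Et3N, −78 → 0 °C; non-aqueous work-up, used directly
Reagents that add atoms: chlorotrimethylsilane, C[Si](C)(C)Cl
Why: Kinetic deprotonation of the only enolisable position (the acetyl CH3) and O-silylation of the enolate; the basic conditions spare the acetals and the silyl ether.

Step 8
Reactants: 17 vanillin
Product: 18 3-methoxy-4-(methoxymethoxy)benzaldehyde
Conditions: MOMCl, i-Pr2NEt, CH2Cl2, 0 °C → rt
Reagents that add atoms: chloromethyl methyl ether, COCCl
Why: Phenol O-alkylation to the MOM acetal under amine base leaves the aldehyde untouched.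

Step 9
Reactants: 16 trimethylsilyl enol ether; 18 3-methoxy-4-(methoxymethoxy)benzaldehyde
Product: 21 (2S)-flavanone with 5-, 7- and 4'-O-MOM groups and the TES-protected side chain at C6, via trichlorosilyl aldolate 19 (not isolated), via cesium alkoxide 20 (not isolated)
Conditions: (S,S)-bisphosphoramide [pentane-1,5-diyl-bridged bis(N-methylphosphoramide) of (S)-N,N'-dimethyl-1,1'-binaphthyl-2,2'-diamine] (5 mol%), SiCl4 (1.5 equiv), i-Pr2NEt (10 mol%), CH2Cl2, −78 °C; then CsF (10 equiv), 18-crown-6, DMF, −78 → 35 °C
Reagents that add atoms: none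
Why: Proposed new method: the phosphoramide-bound trichlorosilyl cation activates aldehyde 18 and the unhindered CH2 terminus of enol silane 16 attacks its Si face in an open transition state (closest known reaction type: the Lewis-base-catalysed SiCl4 Mukaiyama aldol of methyl-ketone enol silanes with aromatic aldehydes), so C2 is set by the catalyst alone. Fluoride then strips silicon from the aldolate oxygen and the alkoxide closes ring C by 6-exo addition–elimination (SNAr) at C8a, a closure known for alkoxides and phenoxides on 2-fluoroaryl ketones (chromone and xanthone syntheses) and for silyl ethers under fluoride, but not yet shown for an aldolate in the same flask. The closure is favoured because the C4 carbonyl is ortho to the C–F carbon and stabilises the Meisenheimer anion at C4a, while both ring-A acetal oxygens are meta to C8a and do not donate to it. The C2–O1 bond is never broken, so the aldol configuration should pass into the flavanone with retention, provided retro-aldol and E1cB loss of the alkoxide are slower than ring closure; the low temperature of the fluoride addition and the intramolecularity are meant to secure this. Regioselectivity needs no control, since only the fluorine-bearing carbon can accept oxygen and O5 stays capped as its acetal. The expelled fluoride re-enters the desilylation, so the closure is self-propagating.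

Step 10
Reactants: 21 protected (2S)-flavanone
Product: 23 tomentodiplacone B, via tris-trimethylsilyl ether 22 (not isolated)
Conditions: Me3SiOTf (8 equiv), 2,2'-bipyridyl (12 equiv), MeCN, 0 °C → rt; then Et3N·3HF, 0 °C → rt
Reagents that add atoms: none
Why: Bipyridyl-buffered silyl triflate exchange should turn the three aryl MOM ethers into aryl silyl ethers, and amine–HF then removes all silyl groups; neither stage is acidic enough to ionise the tertiary allylic alcohol or add a phenol across the 2'',3''-alkene, nor basic enough to open the flavanone, so C2 is kept.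

**Compound list**

1 | geranyl acetate, (2E)-3,7-dimethylocta-2,6-dien-1-yl acetate | CC(=O)OC/C=C(\C)CCC=C(C)C | starting material
2 | (2E)-5-(3,3-dimethyloxiran-2-yl)-3-methylpent-2-en-1-yl acetate (racemic) | CC(=O)OC/C=C(\C)CCC1OC1(C)C | intermediate
3 | (2E)-7-hydroxy-3,7-dimethyl-6-(phenylselanyl)oct-2-en-1-yl acetate | CC(=O)OC/C=C(\C)CCC([Se]c1ccccc1)C(C)(C)O | intermediate
4 | (2E)-7-hydroxy-3,7-dimethyl-6-(phenylseleninyl)oct-2-en-1-yl acetate | CC(=O)OC/C=C(\C)CCC([Se](=O)c1ccccc1)C(C)(C)O | intermediate
5 | (2E,5E)-7-hydroxy-3,7-dimethylocta-2,5-dien-1-yl acetate | CC(=O)OC/C=C(\C)C/C=C/C(C)(C)O | intermediate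
6 | (2E,5E)-3,7-dimethyl-7-[(triethylsilyl)oxy]octa-2,5-dien-1-yl acetate | CC(=O)OC/C=C(\C)C/C=C/C(C)(C)O[Si](CC)(CC)CC | intermediate
7 | 5-fluorobenzene-1,3-diol | Oc1cc(O)cc(F)c1 | starting material
8 | 1-fluoro-3,5-bis(methoxymethoxy)benzene | COCOc1cc(F)cc(OCOC)c1 | intermediate
9 | [4-fluoro-2,6-bis(methoxymethoxy)phenyl]lithium | [Li]c1c(OCOC)cc(F)cc1OCOC | intermediate
10 | chloro[4-fluoro-2,6-bis(methoxymethoxy)phenyl]zinc | Cl[Zn]c1c(OCOC)cc(F)cc1OCOC | intermediate
11 | 5-fluoro-1,3-bis(methoxymethoxy)-2-[(2E,5E)-3,7-dimethyl-7-(triethylsilyloxy)octa-2,5-dien-1-yl]benzene | COCOc1cc(F)cc(OCOC)c1C/C=C(\C)C/C=C/C(C)(C)O[Si](CC)(CC)CC | intermediate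
12 | {6-fluoro-2,4-bis(methoxymethoxy)-3-[(2E,5E)-3,7-dimethyl-7-(triethylsilyloxy)octa-2,5-dien-1-yl]phenyl}lithium | [Li]c1c(F)cc(OCOC)c(C/C=C(\C)C/C=C/C(C)(C)O[Si](CC)(CC)CC)c1OCOC | intermediate
13 | lithium 1-{6-fluoro-2,4-bis(methoxymethoxy)-3-[(2E,5E)-3,7-dimethyl-7-(triethylsilyloxy)octa-2,5-dien-1-yl]phenyl}-1-[methoxy(methyl)amino]ethan-1-olate | CC(O[Li])(N(C)OC)c1c(F)cc(OCOC)c(C/C=C(\C)C/C=C/C(C)(C)O[Si](CC)(CC)CC)c1OCOC | intermediate
14 | 1-{6-fluoro-2,4-bis(methoxymethoxy)-3-[(2E,5E)-3,7-dimethyl-7-(triethylsilyloxy)octa-2,5-dien-1-yl]phenyl}ethan-1-one | CC(=O)c1c(F)cc(OCOC)c(C/C=C(\C)C/C=C/C(C)(C)O[Si](CC)(CC)CC)c1OCOC | intermediate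
15 | lithium enolate of ketone 14 | C=C(O[Li])c1c(F)cc(OCOC)c(C/C=C(\C)C/C=C/C(C)(C)O[Si](CC)(CC)CC)c1OCOC | intermediate
16 | trimethylsilyl enol ether of ketone 14, [1-arylethenyl]oxy(trimethyl)silane | C=C(O[Si](C)(C)C)c1c(F)cc(OCOC)c(C/C=C(\C)C/C=C/C(C)(C)O[Si](CC)(CC)CC)c1OCOC | intermediate
17 | vanillin, 4-hydroxy-3-methoxybenzaldehyde | COc1cc(C=O)ccc1O | starting material
18 | 3-methoxy-4-(methoxymethoxy)benzaldehyde | COCOc1ccc(C=O)cc1OC | intermediate
19 | (3S)-1-{6-fluoro-2,4-bis(methoxymethoxy)-3-[(2E,5E)-3,7-dimethyl-7-(triethylsilyloxy)octa-2,5-dien-1-yl]phenyl}-3-[3-methoxy-4-(methoxymethoxy)phenyl]-3-(trichlorosilyloxy)propan-1-one | Cl[Si](Cl)(Cl)O[C@@H](CC(=O)c1c(F)cc(OCOC)c(C/C=C(\C)C/C=C/C(C)(C)O[Si](CC)(CC)CC)c1OCOC)c1ccc(OCOC)c(OC)c1 | intermediate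
20 | cesium (1S)-alkoxide of the aldol (the 3-oxido analogue of 19) | [Cs+].[O-][C@@H](CC(=O)c1c(F)cc(OCOC)c(C/C=C(\C)C/C=C/C(C)(C)O[Si](CC)(CC)CC)c1OCOC)c1ccc(OCOC)c(OC)c1 | intermediate
21 | (2S)-2-[3-methoxy-4-(methoxymethoxy)phenyl]-5,7-bis(methoxymethoxy)-6-[(2E,5E)-3,7-dimethyl-7-(triethylsilyloxy)octa-2,5-dien-1-yl]-2,3-dihydro-4H-chromen-4-one | COc1cc([C@@H]2CC(=O)c3c(cc(OCOC)c(C/C=C(\C)C/C=C/C(C)(C)O[Si](CC)(CC)CC)c3OCOC)O2)ccc1OCOC | intermediate
22 | (2S)-2-[3-methoxy-4-(trimethylsilyloxy)phenyl]-5,7-bis(trimethylsilyloxy)-6-[(2E,5E)-3,7-dimethyl-7-(triethylsilyloxy)octa-2,5-dien-1-yl]-2,3-dihydro-4H-chromen-4-one | COc1cc([C@@H]2CC(=O)c3c(cc(O[Si](C)(C)C)c(C/C=C(\C)C/C=C/C(C)(C)O[Si](CC)(CC)CC)c3O[Si](C)(C)C)O2)ccc1O[Si](C)(C)C | intermediate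
23 | tomentodiplacone B, (2S)-5,7-dihydroxy-2-(4-hydroxy-3-methoxyphenyl)-6-[(2E,5E)-7-hydroxy-3,7-dimethylocta-2,5-dien-1-yl]-2,3-dihydro-4H-chromen-4-one | COc1cc([C@@H]2CC(=O)c3c(cc(O)c(C/C=C(\C)C/C=C/C(C)(C)O)c3O)O2)ccc1O | target

**Step count and risks**

Total step count: 10. Longest linear sequence: 8 (steps 1, 2, 3, 5, 6, 7, 9, 10).

Steps most likely to fail:

1. Step 9 (bears the label). Once fluoride frees the aldolate oxygen, retro-aldol cleavage or E1cB elimination of that oxygen may outrun attack on the fluoroarene. This would erode enantiopurity or divert material to an open-chain enone; the electron-rich ring A may also slow the substitution. Fallback with known reaction types, in which C2 is set by conjugate arylation instead of aldol: setting out from ketone 14, Claisen formylation (NaH, HCO2Et, THF) should give the hydroxymethylene ketone F1. Heating its sodium enolate in DMF closes the ring by enolate O-arylation (SNAr, no stereocentre at risk) to the chromone F2. Rhodium-catalysed asymmetric 1,4-addition of commercial 2-methoxy-4-(4,4,5,5-tetramethyl-1,3,2-dioxaborolan-2-yl)phenol ([Rh(OH)(C8H12)]2, chiral biaryl diphosphine of the antipode that leads to 2S, aqueous dioxane) should give the 4'-hydroxyflavanone F3. Under the conditions of step 10 this comes back to the route at target 23.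

2. Step 5. The π-allylpalladium intermediate may isomerise (loss of 2E geometry, attack at the branched terminus) or undergo β-hydride elimination, or oxidative addition of the acetate may be too slow for the hindered arylzinc. Fallback by copper-mediated SN2 displacement instead of π-allyl chemistry: setting out from acetate 6, methanolysis (K2CO3, MeOH) should give the allylic alcohol F4, and an Appel reaction (CBr4, PPh3, CH2Cl2, 0 °C) the allylic bromide F5. Aryllithium 9, made from 8 as in step 5, is converted with CuBr·SMe2 into the arylcopper F6, which should displace the bromide directly and return to the route at 11.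

3. Step 6. The ortho-fluoroaryllithium may lose LiF to an aryne, or be quenched by proton transfer from the amide or from the doubly activated side-chain CH2, before acylation is complete. Fallback by carbonyl addition and oxidation instead of direct acylation: setting out from 11, lithiation as in step 6 and trapping with acetaldehyde at −78 °C (faster than amide acylation) should give the carbinol F7. Oxidation with Dess–Martin periodinane (CH2Cl2, NaHCO3) comes back to the route at 14.

Further compounds
F1 | step 9 | 1-{6-fluoro-2,4-bis(methoxymethoxy)-3-[(2E,5E)-3,7-dimethyl-7-(triethylsilyloxy)octa-2,5-dien-1-yl]phenyl}-3-hydroxyprop-2-en-1-one (hydroxymethylene ketone) | OC=CC(=O)c1c(F)cc(OCOC)c(C/C=C(\C)C/C=C/C(C)(C)O[Si](CC)(CC)CC)c1OCOC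
F2 | step 9 | 5,7-bis(methoxymethoxy)-6-[(2E,5E)-3,7-dimethyl-7-(triethylsilyloxy)octa-2,5-dien-1-yl]-4H-chromen-4-one | O=c1ccoc2cc(OCOC)c(C/C=C(\C)C/C=C/C(C)(C)O[Si](CC)(CC)CC)c(OCOC)c12
F3 | step 9 | (2S)-2-(4-hydroxy-3-methoxyphenyl)-5,7-bis(methoxymethoxy)-6-[(2E,5E)-3,7-dimethyl-7-(triethylsilyloxy)octa-2,5-dien-1-yl]-2,3-dihydro-4H-chromen-4-one | COc1cc([C@@H]2CC(=O)c3c(cc(OCOC)c(C/C=C(\C)C/C=C/C(C)(C)O[Si](CC)(CC)CC)c3OCOC)O2)ccc1O
F4 | step 5 | (2E,5E)-3,7-dimethyl-7-(triethylsilyloxy)octa-2,5-dien-1-ol | OC/C=C(\C)C/C=C/C(C)(C)O[Si](CC)(CC)CC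
F5 | step 5 | (2E,5E)-1-bromo-3,7-dimethyl-7-(triethylsilyloxy)octa-2,5-diene | BrC/C=C(\C)C/C=C/C(C)(C)O[Si](CC)(CC)CC
F6 | step 5 | [4-fluoro-2,6-bis(methoxymethoxy)phenyl]copper | [Cu]c1c(OCOC)cc(F)cc1OCOC
F7 | step 6 | 1-{6-fluoro-2,4-bis(methoxymethoxy)-3-[(2E,5E)-3,7-dimethyl-7-(triethylsilyloxy)octa-2,5-dien-1-yl]phenyl}ethan-1-ol (racemic at the carbinol) | CC(O)c1c(F)cc(OCOC)c(C/C=C(\C)C/C=C/C(C)(C)O[Si](CC)(CC)CC)c1OCOC
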